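## Analysis of the target

The target is a germacranolide: a cyclodeca-1(10),4-diene (C1–C10) fused trans across C6–C7 to an α-methylene-γ-butyrolactone (O6–C12–C11–C7, with the exocyclic methylene C13 on C11). C10 carries the C14 methyl ester and C4 the C15 hydroxymethyl group. In both ring alkenes the ring carbons are cis to each other (C2/C9 and C3/C6), although each is E by the sequence rules because the oxygenated substituent outranks the ring carbon. The four stereocentres are contiguous, C6 (R), C7 (S), C8 (S) and C9 (S): O6 and C11 are trans on the lactone, C8 bears the methacrylate and C9 the acetate, and O8 and O9 are syn when the C7–C10 chain is drawn extended. Sensitive features are two acrylate-type Michael acceptors (the methylene lactone and the methacrylate), an allylic acetate that is part of a 2-(1-acyloxyalkyl)acrylate, vicinal esters that can migrate, and a C8 oxygen that can compete with O6 for the lactone carbonyl. The difficulty is threefold: a ten-membered ring with two cis trisubstituted alkenes, three neighbouring oxygens with three different roles, and control of C6–C9 without a rigid template. The strategy rests on the C6–C7–C8 segment: O6, the C7–C11 bond and O8 lie on three consecutive carbons, which is the pattern left when a carbon nucleophile held on O6 opens a C7–C8 epoxide at C7 and the epoxide oxygen stays on C8.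

## Retrosynthetic reasoning

Peripheral groups (33 ⇒ 32 ⇒ 31 ⇒ 30 ⇒ 29). The C15 silyl ether of 32 is cut last, because a primary allylic silyl ether survives every earlier reagent and can be removed without touching the esters. Before that, the methacrylate on O8 (32 from 31) and the acetate on O9 (30 from 29) are removed in turn. They go on late because neither survives enolate chemistry. O8 stays silylated until O9 is acetylated, so the two hydroxyls are never free together.

C9–C10 (29 ⇒ 28). The ten-membered ring of 29 is opened between the carbinol C9 and the vinylic C10, back to iodo aldehyde 28. This cut is preferred over C1=C10 or a ring C–C single bond because the forward reaction, an intramolecular Nozaki–Hiyama–Kishi addition, makes the allylic alcohol beside the ester-bearing alkene in one event. The alkene geometry is carried in from an acyclic alkenyl iodide, so the ring-closing step does not have to choose between alkene isomers. It has to achieve closure over oligomerisation and attack on the correct face of the C9 aldehyde.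

C1=C10 and the C9 oxidation level (28 ⇒ 27 ⇒ 26 ⇒ 25). Aldehyde 28 comes from the p-methoxybenzyl ether 26 through alcohol 27, and 26 from aldehyde 25 by cutting C1=C10. The forward reaction is a Wittig olefination that brings in C10, C14 and the iodine together. The ester ends trans to C2, which places iodine, and later C9, cis to C2. C1 is carried as a dioxolane in 23 until this point, so the two aldehydes of the endgame are released one after the other.

C11=C13 (25 ⇒ 23 ⇒ 21 ⇒ 20). The exocyclic methylene is removed next. The aminomethylation–elimination is placed on lactone 20, which has no other enolisable or electrophilic carbonyl group. This avoids forming a lactone enolate later in the presence of the iodo enoate, the acetate or the ring enoate.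

C11 ester and O8 protection (20 ⇒ 19 ⇒ 18). Lactone 20 is traced to the C11 ester 19 by dealkoxycarbonylation, and 19 to hydroxy lactone 18 by silylation of O8. The ester has done its work once C7–C11 exists and must go before the methylene is put on the same carbon. O8 is capped first so that it cannot attack either carbonyl during the hot dealkoxycarbonylation.

C7–C11, the key disconnection (18 ⇒ 17). Cutting the C7–C11 bond of 18, and not O6–C12, turns the lactone carbonyl into a tether: the precursor is the malonate 17 of an epoxy alcohol. The gain is that the lactone ring, the C7 stereocentre and O8 all derive from the epoxide, so the triad C6/C7/C8 reduces to one carbinol and one trans epoxide. The forward reaction has to open the epoxide at C7 only, with inversion, and leave the liberated O8 unacylated.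

Ester and epoxide (17 ⇒ 15 + 16; 15 ⇒ 14). Malonate 17 is the ester of epoxy alcohol 15 with acid chloride 16. Epoxy alcohol 15 is the Sharpless epoxidation product of the bis-allylic alcohol 14. Only the C7=C8 alkene is taken back from an epoxide: for the C6 configuration of 14 it is the matched alkene, whereas C4=C5 is mismatched and carries a substituent cis to the carbinol.

C6–C7 (14 ⇒ 12 ⇒ 8 + 10; 10 ⇒ 9). The E alkene of 14 is taken back to the alkyne of 12, and 12 is cut at C6–C7 into enal 8 and alkyne 10, the p-methoxybenzyl ether of alcohol 9. An alkyne is chosen as the C7–C9 unit because its addition to an aldehyde can be made enantioselective and its hydroxyl-directed reduction gives only the E alkene.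

C3–C4 and the C4=C5 geometry (8 ⇒ 7 ⇒ 4 + 5; 4 ⇒ 2 ⇒ 1). Enal 8 is the oxidation product of allylic alcohol 7, which is cut at C3–C4 into alkenyl iodide 4 and the C1–C3 unit 5, joined through borane 6. The point of this cut is the alkene geometry, C6 cis to C3: in 4 it is fixed by the cyclic intermediate 3 formed from alkynol 2, the monosilyl ether of diol 1. A one-step carbometallation of 2 with a C1–C3 organometallic would be shorter, but it places a metal β to the silyloxy group under forcing conditions, where loss of silanolate to an allene is a known escape.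

## Alternatives that were turned down

Alternative 1: The disconnection is C1=C10. The alkene is replaced by a sulfonyl bridge, so the ten-membered carbocycle comes from an eleven-membered thia-ring, the α-chloro sulfone A1 (sulfur between C1 and C10, chlorine on C1). In the forward direction KOtBu removes the C10 proton, the carbanion displaces chloride from C1 to give episulfone A2, and loss of SO2 leaves the C1=C10 alkene of cyclodecadiene A3 (Ramberg–Bäcklund contraction).
- For it: a ring one atom larger, closed through a carbon–sulfur bond, is easier to make than a ten-membered ring closed through a carbon–carbon bond. C9 is already in place before the contraction, so no stereocentre is created while the ring forms. On this point it is stronger than the chosen route, whose ring closure also has to set C9.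
- Against it: the C10 carbanion is stabilised by both the sulfone and the ester and is a reluctant nucleophile for the 1,3-displacement. The C9 silyloxy group sits β to it and can be expelled by E1cB elimination. The geometry of the new trisubstituted alkene is decided only by how A2 forms and collapses within the ring. The tert-butoxide also meets an enolisable lactone, and sulfur has to be oxidised next to two trisubstituted alkenes.
- Comparison: the alternative does not address how C6, C7, C8 and the lactone arise. The chosen strategy derives all three centres and the lactone from one carbinol and one epoxide, and it fixes the C1=C10 geometry in an acyclic alkenyl iodide before the ring is closed. Step count is comparable, since the sulfone needs its own installation, oxidation and chlorination.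

Alternative 2: The lactone is disconnected last, at O6–C12 and C11–C12, with carbon monoxide as C12. The precursor is the ten-membered homopropargylic alcohol A4, with a free C6 hydroxyl and a C7 ethynyl group (C11≡C13) beside the finished methacrylate and acetate. In the forward step PdCl2(PPh3)2 and SnCl2 under CO insert CO into the O6–palladium bond; the acyl unit adds across the alkyne in the exo sense and protonolysis releases the α-methylene lactone A5. A5 is the C15 silyl ether of the target and the same compound as 32 of the chosen route.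
- For it: C12, the lactone ring and the exocyclic alkene arrive in one catalytic step without enolate chemistry, and the Michael acceptor exists only for the last two steps. In step economy for the lactone (one step against steps 9–14 here) and in sparing the methylene lactone a long endgame it is clearly stronger.
- Against it: A4 must already contain C6, C7, C8 and C9, with the C6 hydroxyl trans to the C7 ethynyl group on a flexible ten-membered ring, and nothing relays one centre to the next. The free C6 hydroxyl is allylic and 1,3 to the C8 methacrylate, so ionisation by the Lewis-acidic tin salt and acyl transfer are both open. Zerovalent palladium formed under CO can ionise the C9 acetate, an activated allylic ester, or engage the other acrylate units.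
- Comparison: the chosen strategy pays for its longer lactone sequence by building the C6–C8 triad on an open chain, where the only nucleophile–electrophile pair that can meet is the one held by the tether.

Alternative 3: The ring is disconnected at C8–C9 with reconnection of C1–C6. The precursor is the 1,2-dialkenylcyclohex-3-en-1-ol A6, in which the tertiary C6 alcohol carries the C7=C8 enol ether and C1 carries the C10=C9 alkoxyacrylate. With KH and 18-crown-6 the alkoxide undergoes an anionic oxy-Cope rearrangement through the diene C8=C7–C6–C1–C10=C9. C8–C9 forms, C1–C6 breaks and the six-membered ring opens to the ten-membered potassium enolate A7, which gives ketone A8 on protonation.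
- For it: the medium ring is made by a sigmatropic ring expansion that needs no high dilution. The C1=C10 enoate is created in the same event, and the C8/C9 relationship is translated from two alkene geometries through an ordered transition state. For the carbocycle and for C8/C9 it is stronger than the chosen route, whose ring closure is an addition of uncertain facial selectivity.
- Against it: A7 has the C8 p-methoxybenzyloxy group β to the enolate, so elimination to an enone is a direct competing path. The push–pull alkoxyacrylate is itself sensitive to KH. The lactone still has to be added to A8 by alkylation at C7 and reduction at C6 of a ten-membered ketone, two steps whose stereochemical outcome depends on ring conformation.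
- Comparison: the chosen strategy gives up the ring expansion but controls C6, C7 and C8 by reagent (alkynylation, epoxidation) and by an SN2 inversion.

Key step: step 10

Remark on the chemistry: locants C1–C15 are those of the target ring and are used for all intermediates; CIP descriptors change with the substituents, although the spatial arrangement is carried through unchanged.

Remark on the chemistry: the antipode of the ProPhenol ligand in step 6 is assigned on the assumption that alkynylzinc addition follows the facial sense of this catalyst in other aldehyde alkynylations; if the sense is reversed the other antipode is used, and step 8 removes the minor C6 enantiomer in either case.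

## Route

Step 1
Reactants: 1 2-butyne-1,4-diol
Product: 2 4-[(tert-butyldimethylsilyl)oxy]but-2-yn-1-ol
Conditions: NaH (1 equiv), THF, 0 °C; t-BuMe2SiCl, 0 °C to rt (diol in threefold excess)
Reagents that add atoms: tert-butyldimethylsilyl chloride, CC(C)(C)[Si](C)(C)Cl
Why: One equivalent of NaH gives the monoalkoxide, which is silylated (Williamson-type O-silylation); with the diol in excess the monoether should dominate and is separated from diol and bis-ether by polarity.

Step 2
Reactants: 2 4-[(tert-butyldimethylsilyl)oxy]but-2-yn-1-ol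
Product: 4 (Z)-4-[(tert-butyldimethylsilyl)oxy]-3-iodobut-2-en-1-ol, via cyclic sodium alkenylaluminate 3 (not isolated)
Conditions: NaAlH2(OCH2CH2OCH3)2, THF, 0 °C; EtOAc; then I2, THF, −78 to 0 °C
Reagents that add atoms: iodine, II
Why: The aluminium alkoxide delivers hydride to the nearer alkyne carbon (C5) in a trans-hydroalumination, giving the five-membered alkenylaluminate 3 with aluminium on C4; iodinolysis of the C–Al bond goes with retention, so iodine on C4 is cis to C6. Regiochemistry and geometry both follow from the ring in 3, and at or below 0 °C the β-silyloxy group should not be expelled.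

Step 3
Reactants: 4 (Z)-4-[(tert-butyldimethylsilyl)oxy]-3-iodobut-2-en-1-ol; 5 2-vinyl-1,3-dioxolane
Product: 7 (2E)-3-{[(tert-butyldimethylsilyl)oxy]methyl}-5-(1,3-dioxolan-2-yl)pent-2-en-1-ol, via alkylborane 6 (not isolated)
Conditions: 5, 9-BBN, THF, 0 °C to rt; then 4, PdCl2(dppf), AsPh3, Cs2CO3, DMF/H2O, rt
Reagents that add atoms: none
Why: Hydroboration puts boron on the terminal carbon of 5, γ to the acetal oxygens, so 6 cannot undergo β-alkoxy elimination; the B-alkyl Suzuki–Miyaura coupling then replaces iodine with retention of geometry and tolerates the free hydroxyl. C3 therefore ends cis to C6, as the C4=C5 alkene of the target requires.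

Step 4
Reactants: 7 (2E)-3-{[(tert-butyldimethylsilyl)oxy]methyl}-5-(1,3-dioxolan-2-yl)pent-2-en-1-ol
Product: 8 (2E)-3-{[(tert-butyldimethylsilyl)oxy]methyl}-5-(1,3-dioxolan-2-yl)pent-2-enal
Conditions: MnO2, CH2Cl2, rt
Reagents that add atoms: none
Why: MnO2 oxidises the primary allylic alcohol to the enal under neutral heterogeneous conditions, which avoids acid- or base-promoted isomerisation of the trisubstituted alkene and leaves the silyl ether and acetal alone.

Step 5
Reactants: 9 prop-2-yn-1-ol
Product: 10 1-methoxy-4-[(prop-2-yn-1-yloxy)methyl]benzene (PMB propargyl ether)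
Conditions: NaH, 4-MeOC6H4CH2Cl, Bu4NI (cat.), THF, 0 °C to rt
Reagents that add atoms: 4-methoxybenzyl chloride, COc1ccc(CCl)cc1
Why: Williamson etherification; the alkoxide forms selectively because the hydroxyl is far more acidic than the acetylenic C–H.

Step 6
Reactants: 8 (2E)-3-{[(tert-butyldimethylsilyl)oxy]methyl}-5-(1,3-dioxolan-2-yl)pent-2-enal; 10 PMB propargyl ether
Product: 12 (4R,5E)-6-{[(tert-butyldimethylsilyl)oxy]methyl}-8-(1,3-dioxolan-2-yl)-1-[(4-methoxybenzyl)oxy]oct-5-en-2-yn-4-ol (C6 R), via methylzinc alkynylide 11 (not isolated)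
Conditions: 10, Me2Zn, (S,S)-ProPhenol (cat.), Ph3PO (cat.), toluene, 0 °C; then 8, 4 °C
Reagents that add atoms: none
Why: Me2Zn deprotonates the alkyne to zinc alkynylide 11, which adds 1,2 to the enal inside the dinuclear zinc–ProPhenol pocket (catalytic asymmetric alkynylation of an α,β-unsaturated aldehyde). Attack on the Si face of the aldehyde sets C6 as R; a small amount of the enantiomer is tolerable because step 8 discriminates against it.

Step 7
Reactants: 12 propargylic alcohol (C6 R)
Product: 14 (2E,4S,5E)-6-{[(tert-butyldimethylsilyl)oxy]methyl}-8-(1,3-dioxolan-2-yl)-1-[(4-methoxybenzyl)oxy]octa-2,5-dien-4-ol (C6 S by priority change), via cyclic sodium alkenylaluminate 13 (not isolated)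
Conditions: NaAlH2(OCH2CH2OCH3)2, THF, 0 °C to rt; aq. potassium sodium tartrate
Reagents that add atoms: none
Why: Hydroxyl-directed trans-hydroalumination gives alkenylaluminate 13 with aluminium on C8, and protonolysis on work-up gives only the E alkene. C6 is untouched, isolated alkenes are inert to the reagent, and the allylic PMB ether is retained at these temperatures.

Step 8
Reactants: 14 bis-allylic alcohol (C6 S, 7E)
Product: 15 (1R,2E)-3-{[(tert-butyldimethylsilyl)oxy]methyl}-5-(1,3-dioxolan-2-yl)-1-[(2R,3R)-3-{[(4-methoxybenzyl)oxy]methyl}oxiran-2-yl]pent-2-en-1-ol (erythro epoxy alcohol; C6 R, C7 R, C8 R)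
Conditions: Ti(OiPr)4, D-(−)-diisopropyl tartrate, t-BuOOH, 4 Å MS, CH2Cl2, −20 °C
Reagents that add atoms: tert-butyl hydroperoxide, CC(C)(C)OO
Why: Sharpless epoxidation of a secondary allylic alcohol in its matched sense: with the D-(−)-tartrate the reagent forms the (7R,8R)-epoxide, and the C6 configuration of 14 is the fast-reacting one, so the erythro epoxy alcohol should form with reagent and substrate control reinforcing. For the same C6 configuration C4=C5 is the mismatched alkene and also carries a substituent cis to the carbinol, so it is spared; any C6 enantiomer of 14 reacts slowly and is left behind.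

Step 9
Reactants: 15 erythro epoxy alcohol; 16 methyl 3-chloro-3-oxopropanoate
Product: 17 (1R,2E)-3-{[(tert-butyldimethylsilyl)oxy]methyl}-5-(1,3-dioxolan-2-yl)-1-[(2R,3R)-3-{[(4-methoxybenzyl)oxy]methyl}oxiran-2-yl]pent-2-en-1-yl methyl malonate
Conditions: pyridine, CH2Cl2, −20 to 0 °C
Reagents that add atoms: none
Why: Acylation of the secondary alcohol by the acid chloride with pyridine as acid scavenger; at or below 0 °C pyridinium chloride should not open the epoxide.

Step 10
Reactants: 17 methyl malonate of the erythro epoxy alcohol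
Product: 18 methyl (3R,4R,5R)-5-[(1E)-2-{[(tert-butyldimethylsilyl)oxy]methyl}-4-(1,3-dioxolan-2-yl)but-1-en-1-yl]-4-{(1S)-1-hydroxy-2-[(4-methoxybenzyl)oxy]ethyl}-2-oxooxolane-3-carboxylate (trans lactone, C11 ester, free O8)
Conditions: NaH (1.05 equiv), THF/DMF, 0 °C to rt; then AcOH, −40 °C
Reagents that add atoms: none
Why: NaH removes a C11 proton of the malonate, and the enolate carbon attacks C7 from the side opposite the epoxide C–O bond, forming C7–C11 and closing the γ-lactone ring O6–C12–C11–C7–C6 in a 5-exo-tet mode. The closest known reaction types are the alkylation of malonate anions by epoxides to give α-alkoxycarbonyl γ-lactones and the 5-exo opening of 2,3-epoxy alcohol carbamates at the proximal carbon. C7 is inverted, and because 17 is the erythro trans epoxide this places C8 trans to C5 on the new ring; C8 keeps its oxygen and configuration, so the carbinol from step 6 and the epoxide from step 8 fix C7 and C8 of the target. The selectivity needed is C7 over C8: attack at C8 would need a six-membered endo transition state in which the nucleophile cannot approach in line with the C8–O bond, whereas the four-atom tether reaches the back of C7 once the ester rotates into its s-trans form, a rotation that is easier in the enolate than in a neutral ester. The C8 alkoxide that is released is protonated at once by the acidic C11–H of the product, so the material rests as the enolate of the 1,3-dicarbonyl lactone, whose carbonyl groups are poor electrophiles; this proton transfer is what keeps O8 from attacking C12 or the methyl ester. Cold quenching with AcOH gives 18; C11 should form as the more stable epimer with the ester trans to the C7 side chain and is destroyed later.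

Step 11
Reactants: 18 hydroxy lactone
Product: 19 methyl (3R,4S,5R)-5-[(1E)-2-{[(tert-butyldimethylsilyl)oxy]methyl}-4-(1,3-dioxolan-2-yl)but-1-en-1-yl]-4-{(1S)-2-[(4-methoxybenzyl)oxy]-1-[(triethylsilyl)oxy]ethyl}-2-oxooxolane-3-carboxylate
Conditions: Et3SiOTf, 2,6-lutidine, CH2Cl2, −78 °C
Reagents that add atoms: triethylsilyl trifluoromethanesulfonate, CC[Si](CC)(CC)OS(=O)(=O)C(F)(F)F
Why: Silylation with a silyl triflate and a hindered pyridine base is fast at −78 °C and non-nucleophilic, so O8 is capped before it can translactonise; any enol silyl ether formed at the 1,3-dicarbonyl is hydrolysed on work-up.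

Step 12
Reactants: 19 O8-silylated ester lactone
Product: 20 (4S,5R)-5-[(1E)-2-{[(tert-butyldimethylsilyl)oxy]methyl}-4-(1,3-dioxolan-2-yl)but-1-en-1-yl]-4-{(1S)-2-[(4-methoxybenzyl)oxy]-1-[(triethylsilyl)oxy]ethyl}oxolan-2-one
Conditions: LiCl, H2O, DMSO, 120 °C
Reagents that add atoms: none
Why: Krapcho dealkoxycarbonylation: chloride attacks the methyl group of the ester, the carboxylate β to the lactone carbonyl loses CO2 and the enolate is protonated by water. The lactone is spared because its alkoxy carbon is secondary, and the neutral medium should leave the silyl ethers, the acetal and the PMB ether in place.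

Step 13
Reactants: 20 lactone (C11 H2)
Product: 21 (3R,4S,5R)-5-[(1E)-2-{[(tert-butyldimethylsilyl)oxy]methyl}-4-(1,3-dioxolan-2-yl)but-1-en-1-yl]-3-[(dimethylamino)methyl]-4-{(1S)-2-[(4-methoxybenzyl)oxy]-1-[(triethylsilyl)oxy]ethyl}oxolan-2-one
Conditions: LiN(iPr)2, THF, −78 °C; then Me2N=CH2 I, −78 °C to rt
Reagents that add atoms: N,N-dimethylmethyleneiminium iodide (Eschenmoser's salt), C=[N+](C)C.[I-]
Why: The lithium enolate of the lactone is aminomethylated by the iminium salt (Mannich reaction) on the face away from the C7 side chain; C11 is the only enolisable position and no leaving group sits β to the enolate. The C11 configuration is of no consequence.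

Step 14
Reactants: 21 Mannich base
Product: 23 (4S,5R)-5-[(1E)-2-{[(tert-butyldimethylsilyl)oxy]methyl}-4-(1,3-dioxolan-2-yl)but-1-en-1-yl]-4-{(1S)-2-[(4-methoxybenzyl)oxy]-1-[(triethylsilyl)oxy]ethyl}-3-methylideneoxolan-2-one, via trimethylammonium iodide 22 (not isolated)
Conditions: MeI, THF, rt; then aq. NaHCO3, EtOAc, rt
Reagents that add atoms: none
Why: N-Methylation gives ammonium salt 22, which loses trimethylamine by base-induced β-elimination under mild bicarbonate conditions to give the exocyclic methylene.

Step 15
Reactants: 23 methylene lactone with C1 dioxolane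
Product: 25 (4S,5R)-5-[(1E)-2-{[(tert-butyldimethylsilyl)oxy]methyl}-5-oxopent-1-en-1-yl]-4-{(1S)-2-[(4-methoxybenzyl)oxy]-1-[(triethylsilyl)oxy]ethyl}-3-methylideneoxolan-2-one (C1 aldehyde), via collidinium triflate 24 (not isolated)
Conditions: Et3SiOTf, 2,4,6-collidine, CH2Cl2, 0 °C; then H2O, rt
Reagents that add atoms: water, O
Why: The silyl triflate activates the dioxolane, collidine traps the oxocarbenium ion as pyridinium salt 24, and water hydrolyses this to the aldehyde. The medium stays basic throughout, so the TBS, TES and PMB ethers should survive where aqueous acid would endanger them.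

Step 16
Reactants: 25 C1 aldehyde
Product: 26 methyl (2Z,6E)-6-{[(tert-butyldimethylsilyl)oxy]methyl}-2-iodo-7-[(2R,3S)-3-{(1S)-2-[(4-methoxybenzyl)oxy]-1-[(triethylsilyl)oxy]ethyl}-4-methylidene-5-oxooxolan-2-yl]hepta-2,6-dienoate
Conditions: Ph3P=CHCO2Me, N-iodosuccinimide, CH2Cl2, −20 °C; then 25, −20 °C to rt
Reagents that add atoms: methyl (triphenylphosphoranylidene)acetate, COC(=O)C=P(c1ccccc1)(c1ccccc1)c1ccccc1; N-iodosuccinimide, O=C1CCC(=O)N1I
Why: Iodination of the stabilised ylide gives the iodo ylide in the flask, which olefinates the aldehyde (Wittig reaction). As with other ester-stabilised ylides the ester should end trans to the chain, giving the (Z)-2-iodo enoate with iodine cis to C2.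

Step 17
Reactants: 26 (Z)-iodo enoate with C9 PMB ether
Product: 27 methyl (2Z,6E)-6-{[(tert-butyldimethylsilyl)oxy]methyl}-7-[(2R,3S)-3-{(1S)-2-hydroxy-1-[(triethylsilyl)oxy]ethyl}-4-methylidene-5-oxooxolan-2-yl]-2-iodohepta-2,6-dienoate
Conditions: DDQ, CH2Cl2/pH 7 buffer, 0 °C
Reagents that add atoms: none
Why: Oxidative cleavage of the p-methoxybenzyl ether by DDQ (hydride abstraction, then hydrolysis of the oxocarbenium ion); the buffer protects the TES ether and none of the alkenes is electron-rich enough to react.

Step 18
Reactants: 27 C9 primary alcohol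
Product: 28 methyl (2Z,6E)-6-{[(tert-butyldimethylsilyl)oxy]methyl}-2-iodo-7-[(2R,3S)-4-methylidene-5-oxo-3-{(1S)-2-oxo-1-[(triethylsilyl)oxy]ethyl}oxolan-2-yl]hepta-2,6-dienoate (C9 aldehyde)
Conditions: Dess–Martin periodinane, NaHCO3, CH2Cl2, 0 °C to rt
Reagents that add atoms: none
Why: Dess–Martin oxidation under buffered, non-basic conditions gives the α-silyloxy aldehyde without epimerising C8; it is used directly.

Step 19
Reactants: 28 iodo aldehyde
Product: 29 methyl (3aS,4S,5S,6E,10E,11aR)-10-{[(tert-butyldimethylsilyl)oxy]methyl}-5-hydroxy-3-methylidene-2-oxo-4-[(triethylsilyl)oxy]-2,3,3a,4,5,8,9,11a-octahydrocyclodeca[b]furan-6-carboxylate (C9 S alcohol)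
Conditions: CrCl2, NiCl2 (cat.), DMSO/THF, rt, 2 mM (slow addition)
Reagents that add atoms: none
Why: Nozaki–Hiyama–Kishi reaction: zerovalent nickel inserts into the C–I bond, the alkenyl group passes to trivalent chromium with retention of geometry, and the alkenylchromium adds to the C9 aldehyde, closing the ten-membered ring at high dilution. The reagent is chemoselective for aldehydes over esters and lactones; C9 is created here, and the 9S alcohol, with O9 syn to O8 along the extended C7–C10 chain, is the isomer taken forward.

Step 20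
Reactants: 29 C9 alcohol
Product: 30 methyl (3aS,4S,5S,6E,10E,11aR)-5-acetoxy-10-{[(tert-butyldimethylsilyl)oxy]methyl}-3-methylidene-2-oxo-4-[(triethylsilyl)oxy]-2,3,3a,4,5,8,9,11a-octahydrocyclodeca[b]furan-6-carboxylate
Conditions: Ac2O, pyridine, DMAP (cat.), CH2Cl2, 0 °C
Reagents that add atoms: acetic anhydride, CC(=O)OC(C)=O
Why: Acetylation of the secondary allylic alcohol under nucleophilic catalysis; the β-substituted 2-(acyloxyalkyl)acrylate that results is much less prone to SN2′ attack by the catalyst than an unsubstituted one.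

Step 21
Reactants: 30 C9 acetate with O8 TES ether
Product: 31 methyl (3aR,4S,5S,6E,10E,11aR)-5-acetoxy-10-{[(tert-butyldimethylsilyl)oxy]methyl}-4-hydroxy-3-methylidene-2-oxo-2,3,3a,4,5,8,9,11a-octahydrocyclodeca[b]furan-6-carboxylate
Conditions: PPTS, MeOH/CH2Cl2, 0 °C
Reagents that add atoms: none
Why: Acid-catalysed methanolysis should remove the secondary TES ether considerably faster than the primary TBS ether; the mildly acidic medium does not promote migration of the neighbouring acetate.

Step 22
Reactants: 31 C8 alcohol
Product: 32 methyl (3aS,4S,5S,6E,10E,11aR)-5-acetoxy-10-{[(tert-butyldimethylsilyl)oxy]methyl}-4-(methacryloyloxy)-3-methylidene-2-oxo-2,3,3a,4,5,8,9,11a-octahydrocyclodeca[b]furan-6-carboxylate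
Conditions: methacrylic anhydride, Et3N, DMAP, CH2Cl2, 0 °C to rt
Reagents that add atoms: methacrylic anhydride, C=C(C)C(=O)OC(=O)C(C)=C
Why: DMAP-catalysed acylation of the C8 hydroxyl (Steglich-type); acylation by the acylpyridinium ion is expected to outpace base-mediated acetyl migration from O9 to O8.

Step 23
Reactants: 32 C15 TBS ether of the target
Product: 33 methyl (3aS,4S,5S,6E,10E,11aR)-5-acetoxy-10-(hydroxymethyl)-4-(methacryloyloxy)-3-methylidene-2-oxo-2,3,3a,4,5,8,9,11a-octahydrocyclodeca[b]furan-6-carboxylate (CNP0179134.2)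
Conditions: HF·pyridine, pyridine, THF, 0 °C to rt
Reagents that add atoms: none
Why: Fluoride cleaves the Si–O bond of the primary TBS ether under buffered acidic conditions; the freed hydroxyl is remote from the esters, so no acyl migration or conjugate addition is expected.

## Compound list

1 | 2-butyne-1,4-diol | OCC#CCO | starting material
2 | 4-[(tert-butyldimethylsilyl)oxy]but-2-yn-1-ol | OCC#CCO[Si](C)(C)C(C)(C)C | intermediate
3 | sodium alkenylaluminate, five-membered ring O6–C6–C5=C4–Al with two 2-methoxyethoxy groups on Al and CH2OTBS on C4 (formed in the flask) | COCCO[Al-]1(OCCOC)OCC=C1CO[Si](C)(C)C(C)(C)C.[Na+] | intermediate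
4 | (Z)-4-[(tert-butyldimethylsilyl)oxy]-3-iodobut-2-en-1-ol | OC/C=C(I)/CO[Si](C)(C)C(C)(C)C | intermediate
5 | 2-vinyl-1,3-dioxolane | C=CC1OCCO1 | starting material
6 | 9-[2-(1,3-dioxolan-2-yl)ethyl]-9-borabicyclo[3.3.1]nonane (formed in the flask) | C1CCC2CCCC1B2CCC1OCCO1 | intermediate
7 | (2E)-3-{[(tert-butyldimethylsilyl)oxy]methyl}-5-(1,3-dioxolan-2-yl)pent-2-en-1-ol | OC/C=C(/CO[Si](C)(C)C(C)(C)C)CCC1OCCO1 | intermediate
8 | (2E)-3-{[(tert-butyldimethylsilyl)oxy]methyl}-5-(1,3-dioxolan-2-yl)pent-2-enal | O=C/C=C(/CO[Si](C)(C)C(C)(C)C)CCC1OCCO1 | intermediate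
9 | prop-2-yn-1-ol | C#CCO | starting material
10 | 1-methoxy-4-[(prop-2-yn-1-yloxy)methyl]benzene | C#CCOCc1ccc(OC)cc1 | intermediate
11 | methyl{3-[(4-methoxybenzyl)oxy]prop-1-yn-1-yl}zinc (formed in the flask) | C[Zn]C#CCOCc1ccc(OC)cc1 | intermediate
12 | (4R,5E)-6-{[(tert-butyldimethylsilyl)oxy]methyl}-8-(1,3-dioxolan-2-yl)-1-[(4-methoxybenzyl)oxy]oct-5-en-2-yn-4-ol | O[C@H](/C=C(/CO[Si](C)(C)C(C)(C)C)CCC1OCCO1)C#CCOCc1ccc(OC)cc1 | intermediate
13 | sodium alkenylaluminate from 12, five-membered ring O6–C6–C7=C8–Al with two 2-methoxyethoxy groups on Al and CH2OPMB on C8 (formed in the flask) | COCCO[Al-]1(OCCOC)O[C@H](/C=C(/CO[Si](C)(C)C(C)(C)C)CCC2OCCO2)C=C1COCc3ccc(OC)cc3.[Na+] | intermediate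
14 | (2E,4S,5E)-6-{[(tert-butyldimethylsilyl)oxy]methyl}-8-(1,3-dioxolan-2-yl)-1-[(4-methoxybenzyl)oxy]octa-2,5-dien-4-ol | O[C@H](/C=C(/CO[Si](C)(C)C(C)(C)C)CCC1OCCO1)/C=C/COCc1ccc(OC)cc1 | intermediate
15 | (1R,2E)-3-{[(tert-butyldimethylsilyl)oxy]methyl}-5-(1,3-dioxolan-2-yl)-1-[(2R,3R)-3-{[(4-methoxybenzyl)oxy]methyl}oxiran-2-yl]pent-2-en-1-ol | O[C@H](/C=C(/CO[Si](C)(C)C(C)(C)C)CCC1OCCO1)[C@H]2O[C@@H]2COCc3ccc(OC)cc3 | intermediate
16 | methyl 3-chloro-3-oxopropanoate | COC(=O)CC(Cl)=O | starting material
17 | (1R,2E)-3-{[(tert-butyldimethylsilyl)oxy]methyl}-5-(1,3-dioxolan-2-yl)-1-[(2R,3R)-3-{[(4-methoxybenzyl)oxy]methyl}oxiran-2-yl]pent-2-en-1-yl methyl malonate | COC(=O)CC(=O)O[C@H](/C=C(/CO[Si](C)(C)C(C)(C)C)CCC1OCCO1)[C@H]2O[C@@H]2COCc3ccc(OC)cc3 | intermediate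
18 | methyl (3R,4R,5R)-5-[(1E)-2-{[(tert-butyldimethylsilyl)oxy]methyl}-4-(1,3-dioxolan-2-yl)but-1-en-1-yl]-4-{(1S)-1-hydroxy-2-[(4-methoxybenzyl)oxy]ethyl}-2-oxooxolane-3-carboxylate | COC(=O)[C@@H]1C(=O)O[C@H](/C=C(/CO[Si](C)(C)C(C)(C)C)CCC2OCCO2)[C@H]1[C@H](O)COCc3ccc(OC)cc3 | intermediate
19 | methyl (3R,4S,5R)-5-[(1E)-2-{[(tert-butyldimethylsilyl)oxy]methyl}-4-(1,3-dioxolan-2-yl)but-1-en-1-yl]-4-{(1S)-2-[(4-methoxybenzyl)oxy]-1-[(triethylsilyl)oxy]ethyl}-2-oxooxolane-3-carboxylate | COC(=O)[C@@H]1C(=O)O[C@H](/C=C(/CO[Si](C)(C)C(C)(C)C)CCC2OCCO2)[C@H]1[C@H](O[Si](CC)(CC)CC)COCc3ccc(OC)cc3 | intermediate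
20 | (4S,5R)-5-[(1E)-2-{[(tert-butyldimethylsilyl)oxy]methyl}-4-(1,3-dioxolan-2-yl)but-1-en-1-yl]-4-{(1S)-2-[(4-methoxybenzyl)oxy]-1-[(triethylsilyl)oxy]ethyl}oxolan-2-one | C1C(=O)O[C@H](/C=C(/CO[Si](C)(C)C(C)(C)C)CCC2OCCO2)[C@H]1[C@H](O[Si](CC)(CC)CC)COCc3ccc(OC)cc3 | intermediate
21 | (3R,4S,5R)-5-[(1E)-2-{[(tert-butyldimethylsilyl)oxy]methyl}-4-(1,3-dioxolan-2-yl)but-1-en-1-yl]-3-[(dimethylamino)methyl]-4-{(1S)-2-[(4-methoxybenzyl)oxy]-1-[(triethylsilyl)oxy]ethyl}oxolan-2-one | CN(C)C[C@@H]1C(=O)O[C@H](/C=C(/CO[Si](C)(C)C(C)(C)C)CCC2OCCO2)[C@H]1[C@H](O[Si](CC)(CC)CC)COCc3ccc(OC)cc3 | intermediate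
22 | N-methyl ammonium iodide of 21 (formed in the flask) | C[N+](C)(C)C[C@@H]1C(=O)O[C@H](/C=C(/CO[Si](C)(C)C(C)(C)C)CCC2OCCO2)[C@H]1[C@H](O[Si](CC)(CC)CC)COCc3ccc(OC)cc3.[I-] | intermediate
23 | (4S,5R)-5-[(1E)-2-{[(tert-butyldimethylsilyl)oxy]methyl}-4-(1,3-dioxolan-2-yl)but-1-en-1-yl]-4-{(1S)-2-[(4-methoxybenzyl)oxy]-1-[(triethylsilyl)oxy]ethyl}-3-methylideneoxolan-2-one | C=C1C(=O)O[C@H](/C=C(/CO[Si](C)(C)C(C)(C)C)CCC2OCCO2)[C@H]1[C@H](O[Si](CC)(CC)CC)COCc3ccc(OC)cc3 | intermediate
24 | 2,4,6-trimethylpyridinium triflate carrying at nitrogen the C1 carbon of 23 with a 2-[(triethylsilyl)oxy]ethoxy group, C1 epimers (formed in the flask) | C=C1C(=O)O[C@H](/C=C(/CO[Si](C)(C)C(C)(C)C)CCC(OCCO[Si](CC)(CC)CC)[n+]2c(C)cc(C)cc2C)[C@H]1[C@H](O[Si](CC)(CC)CC)COCc3ccc(OC)cc3.[O-]S(=O)(=O)C(F)(F)F | intermediate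
25 | (4S,5R)-5-[(1E)-2-{[(tert-butyldimethylsilyl)oxy]methyl}-5-oxopent-1-en-1-yl]-4-{(1S)-2-[(4-methoxybenzyl)oxy]-1-[(triethylsilyl)oxy]ethyl}-3-methylideneoxolan-2-one | C=C1C(=O)O[C@H](/C=C(/CO[Si](C)(C)C(C)(C)C)CCC=O)[C@H]1[C@H](O[Si](CC)(CC)CC)COCc2ccc(OC)cc2 | intermediate
26 | methyl (2Z,6E)-6-{[(tert-butyldimethylsilyl)oxy]methyl}-2-iodo-7-[(2R,3S)-3-{(1S)-2-[(4-methoxybenzyl)oxy]-1-[(triethylsilyl)oxy]ethyl}-4-methylidene-5-oxooxolan-2-yl]hepta-2,6-dienoate | C=C1C(=O)O[C@H](/C=C(/CO[Si](C)(C)C(C)(C)C)CC/C=C(\I)C(=O)OC)[C@H]1[C@H](O[Si](CC)(CC)CC)COCc2ccc(OC)cc2 | intermediate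
27 | methyl (2Z,6E)-6-{[(tert-butyldimethylsilyl)oxy]methyl}-7-[(2R,3S)-3-{(1S)-2-hydroxy-1-[(triethylsilyl)oxy]ethyl}-4-methylidene-5-oxooxolan-2-yl]-2-iodohepta-2,6-dienoate | C=C1C(=O)O[C@H](/C=C(/CO[Si](C)(C)C(C)(C)C)CC/C=C(\I)C(=O)OC)[C@H]1[C@H](O[Si](CC)(CC)CC)CO | intermediate
28 | methyl (2Z,6E)-6-{[(tert-butyldimethylsilyl)oxy]methyl}-2-iodo-7-[(2R,3S)-4-methylidene-5-oxo-3-{(1S)-2-oxo-1-[(triethylsilyl)oxy]ethyl}oxolan-2-yl]hepta-2,6-dienoate | C=C1C(=O)O[C@H](/C=C(/CO[Si](C)(C)C(C)(C)C)CC/C=C(\I)C(=O)OC)[C@H]1[C@H](O[Si](CC)(CC)CC)C=O | intermediate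
29 | methyl (3aS,4S,5S,6E,10E,11aR)-10-{[(tert-butyldimethylsilyl)oxy]methyl}-5-hydroxy-3-methylidene-2-oxo-4-[(triethylsilyl)oxy]-2,3,3a,4,5,8,9,11a-octahydrocyclodeca[b]furan-6-carboxylate | CC[Si](CC)(CC)O[C@H]1[C@H]2C(=C)C(=O)O[C@@H]2/C=C(/CO[Si](C)(C)C(C)(C)C)CC/C=C(/C(=O)OC)[C@@H]1O | intermediate
30 | methyl (3aS,4S,5S,6E,10E,11aR)-5-acetoxy-10-{[(tert-butyldimethylsilyl)oxy]methyl}-3-methylidene-2-oxo-4-[(triethylsilyl)oxy]-2,3,3a,4,5,8,9,11a-octahydrocyclodeca[b]furan-6-carboxylate | CC[Si](CC)(CC)O[C@H]1[C@H]2C(=C)C(=O)O[C@@H]2/C=C(/CO[Si](C)(C)C(C)(C)C)CC/C=C(/C(=O)OC)[C@@H]1OC(C)=O | intermediate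
31 | methyl (3aR,4S,5S,6E,10E,11aR)-5-acetoxy-10-{[(tert-butyldimethylsilyl)oxy]methyl}-4-hydroxy-3-methylidene-2-oxo-2,3,3a,4,5,8,9,11a-octahydrocyclodeca[b]furan-6-carboxylate | O[C@H]1[C@H]2C(=C)C(=O)O[C@@H]2/C=C(/CO[Si](C)(C)C(C)(C)C)CC/C=C(/C(=O)OC)[C@@H]1OC(C)=O | intermediate
32 | methyl (3aS,4S,5S,6E,10E,11aR)-5-acetoxy-10-{[(tert-butyldimethylsilyl)oxy]methyl}-4-(methacryloyloxy)-3-methylidene-2-oxo-2,3,3a,4,5,8,9,11a-octahydrocyclodeca[b]furan-6-carboxylate | C=C(C)C(=O)O[C@H]1[C@H]2C(=C)C(=O)O[C@@H]2/C=C(/CO[Si](C)(C)C(C)(C)C)CC/C=C(/C(=O)OC)[C@@H]1OC(C)=O | intermediate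
33 | methyl (3aS,4S,5S,6E,10E,11aR)-5-acetoxy-10-(hydroxymethyl)-4-(methacryloyloxy)-3-methylidene-2-oxo-2,3,3a,4,5,8,9,11a-octahydrocyclodeca[b]furan-6-carboxylate (CNP0179134.2) | C=C(C)C(=O)O[C@H]1[C@H]2C(=C)C(=O)O[C@@H]2/C=C(/CO)CC/C=C(/C(=O)OC)[C@@H]1OC(C)=O | target

## Step count and least certain steps

Total step count: 23. Longest linear sequence: 22 steps (from 1 through steps 1–4 and 6–23); step 5 is a one-step branch.

Step 10 (key step). The closure may be slow, because the ester tether has to leave its preferred geometry, and intermolecular acylation of the enolate can then compete. After closure, transfer of an acyl group to O8 (translactonisation, or lactonisation onto the C11 ester) can follow if the alkoxide is not protonated quickly. The fallback sets out from 15 and changes the stabilising group and the way it is removed. Esterification of 15 with (phenylsulfonyl)acetic acid (N,N′-dicyclohexylcarbodiimide, DMAP) would give the (phenylsulfonyl)acetate F1. Its softer sulfonyl-stabilised carbanion (NaH, THF/DMF) should open the epoxide at C7 to the α-sulfonyl hydroxy lactone F2, which has no second ester for O8 to attack. Silylation as in step 11 would give the triethylsilyl ether F3, and reductive desulfonylation with SmI2 (THF/MeOH, −78 °C) comes back to the route at 20, bypassing step 12.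

Step 19. The addition may take the wrong face of the C9 aldehyde (an open-chain Felkin-type preference would place O9 anti to O8). Intermolecular coupling may compete with ring closure. The alkenylchromium, being α to an ester, may react sluggishly or lose its geometry. The fallback addresses the stereochemical failure and sets out from 28. If the ring closes mainly to the C9 epimer, that alcohol, the 9R epimer of 29 F4, is converted directly into 30 by Mitsunobu esterification with AcOH (PPh3, diisopropyl azodicarboxylate, THF), which inverts C9 and installs the acetate in one operation, returning to the route at 30.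

Step 6. The hindered β,β-disubstituted enal may react slowly, so that uncatalysed racemic addition lowers the enantioselectivity, or the facial sense may be opposite to that assumed. The fallback sets out from 8 and moves the control of C6 to the epoxidation. Addition of the lithium acetylide of 10 (n-BuLi, THF, −78 °C) would give the racemic propargylic alcohol F5, and reduction as in step 7 the racemic dienol F6. The epoxidation of step 8, run to about half conversion, then acts as a kinetic resolution in which only the 4S enantiomer is converted, returning to the route at 15 at the cost of half the material.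

Step 12. At 120 °C the TES ether may be lost, after which O8 can translactonise, and the substrate is exposed to prolonged heating. The fallback sets out from 19 and uses the C11 carboxyl group instead of discarding it. Cleavage of the methyl ester with Me3SnOH (1,2-dichloroethane, 80 °C) would give the α-carboxy lactone F7. Decarboxylative Mannich methylenation (aqueous HCHO, Et2NH; then NaOAc/AcOH, warm) returns to the route at 23, so steps 13 and 14 are not needed.

Step 21. Methanolysis of the hindered ring TES ether may be slow enough for loss of the primary allylic TBS ether to compete. The fallback sets out from 30. Both silyl groups are removed with HF·pyridine (THF/pyridine) to give the 8,15-diol F8, and the primary allylic hydroxyl is re-silylated selectively (t-BuMe2SiCl, imidazole, CH2Cl2, −20 °C), returning to the route at 31.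

## Further compounds

F1 | step 10 | (1R,2E)-3-{[(tert-butyldimethylsilyl)oxy]methyl}-5-(1,3-dioxolan-2-yl)-1-[(2R,3R)-3-{[(4-methoxybenzyl)oxy]methyl}oxiran-2-yl]pent-2-en-1-yl (phenylsulfonyl)acetate | O=C(CS(=O)(=O)c1ccccc1)O[C@H](/C=C(/CO[Si](C)(C)C(C)(C)C)CCC2OCCO2)[C@H]3O[C@@H]3COCc4ccc(OC)cc4
F2 | step 10 | α-(phenylsulfonyl) analogue of 18: trans lactone with C11 phenylsulfonyl group and free O8 | O=S(=O)(c1ccccc1)[C@@H]1C(=O)O[C@H](/C=C(/CO[Si](C)(C)C(C)(C)C)CCC2OCCO2)[C@H]1[C@H](O)COCc3ccc(OC)cc3
F3 | step 10 | O8 triethylsilyl ether of F2 | O=S(=O)(c1ccccc1)[C@@H]1C(=O)O[C@H](/C=C(/CO[Si](C)(C)C(C)(C)C)CCC2OCCO2)[C@H]1[C@H](O[Si](CC)(CC)CC)COCc3ccc(OC)cc3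
F4 | step 19 | 9R epimer of 29 | CC[Si](CC)(CC)O[C@H]1[C@H]2C(=C)C(=O)O[C@@H]2/C=C(/CO[Si](C)(C)C(C)(C)C)CC/C=C(/C(=O)OC)[C@H]1O
F5 | step 6 | racemic 12 | OC(/C=C(/CO[Si](C)(C)C(C)(C)C)CCC1OCCO1)C#CCOCc1ccc(OC)cc1
F6 | step 6 | racemic 14 | OC(/C=C(/CO[Si](C)(C)C(C)(C)C)CCC1OCCO1)/C=C/COCc1ccc(OC)cc1
F7 | step 12 | C11 carboxylic acid corresponding to 19 | OC(=O)[C@@H]1C(=O)O[C@H](/C=C(/CO[Si](C)(C)C(C)(C)C)CCC2OCCO2)[C@H]1[C@H](O[Si](CC)(CC)CC)COCc3ccc(OC)cc3
F8 | step 21 | 8,15-diol: 30 without both silyl groups | O[C@H]1[C@H]2C(=C)C(=O)O[C@@H]2/C=C(/CO)CC/C=C(/C(=O)OC)[C@@H]1OC(C)=O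
A1 | alternative 1 | eleven-membered α-chloro sulfone, sulfur between C1 and C10, chlorine on C1 (C1 and C10 unspecified) | COc1ccc(CO[C@H]2[C@H]3CC(=O)O[C@@H]3/C=C(/CO[Si](C)(C)C(C)(C)C)CCC(Cl)S(=O)(=O)C(C(=O)OC)[C@@H]2O[Si](CC)(CC)CC)cc1
A2 | alternative 1 | episulfone across C1 and C10 (C1 and C10 unspecified) | COc1ccc(CO[C@H]2[C@H]3CC(=O)O[C@@H]3/C=C(/CO[Si](C)(C)C(C)(C)C)CCC4C(C(=O)OC)(S4(=O)=O)[C@@H]2O[Si](CC)(CC)CC)cc1
A3 | alternative 1 | protected cyclodecadiene with saturated trans lactone, C8 PMB ether and C9 TES ether | COc1ccc(CO[C@H]2[C@H]3CC(=O)O[C@@H]3/C=C(/CO[Si](C)(C)C(C)(C)C)CC/C=C(/C(=O)OC)[C@@H]2O[Si](CC)(CC)CC)cc1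
A4 | alternative 2 | ten-membered homopropargylic alcohol: free C6 hydroxyl, C7 ethynyl, C8 methacrylate, C9 acetate, C15 TBS ether | C=C(C)C(=O)O[C@H]1[C@@H](C#C)[C@H](O)/C=C(/CO[Si](C)(C)C(C)(C)C)CC/C=C(/C(=O)OC)[C@@H]1OC(C)=O
A5 | alternative 2 | C15 TBS ether of the target (identical with 32) | C=C(C)C(=O)O[C@H]1[C@H]2C(=C)C(=O)O[C@@H]2/C=C(/CO[Si](C)(C)C(C)(C)C)CC/C=C(/C(=O)OC)[C@@H]1OC(C)=O
A6 | alternative 3 | 1,2-dialkenylcyclohex-3-en-1-ol: tertiary C6 alcohol with C7=C8 PMB enol ether, C1 bearing the C10=C9 methoxymethoxy acrylate (configurations unspecified) | OC1(C=COCc2ccc(OC)cc2)C=C(CO[Si](C)(C)C(C)(C)C)CCC1C(=COCOC)C(=O)OC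
A7 | alternative 3 | potassium C6 enolate of the ten-membered ring (enolate geometry unspecified) | COc1ccc(CO[C@H]2C=C([O-])/C=C(/CO[Si](C)(C)C(C)(C)C)CC/C=C(/C(=O)OC)[C@@H]2OCOC)cc1.[K+]
A8 | alternative 3 | ten-membered C6 ketone with C8 PMB ether, C9 MOM ether and C1=C10 enoate | COc1ccc(CO[C@H]2CC(=O)/C=C(/CO[Si](C)(C)C(C)(C)C)CC/C=C(/C(=O)OC)[C@@H]2OCOC)cc1
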